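The route rests on building arene G, the resorcinol ring fused to dihydrofuran ring 3, from an acyclic α-diazo enone and ethoxyacetylene. Arene G bears carbon substituents on the neighbouring atoms C3a and C4, and C4 is meta to both O1 and the C6 oxygen; one photochemical Wolff, (2+2) and electrocyclisation cascade forms three C–C bonds and delivers exactly this pattern, with chloride at C4 and a free phenol for closing ring 3. The precursor is a (Z)-α-chloro-α'-diazo enone whose side chain carries the C3 centre, set by an Evans aldol reaction. Since rings 1 and 3 are identical, the benzannulation product supplies both halves, which ring 2 then joins.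

Key step: step 8

Remarks on the chemistry (assumptions):
- Labels: the dihydrofuran rings are numbered 1 to 3 from the stilbene end, and the benzo rings fused to them are arenes A, D and G. Locants O1, C2, C3, C3a, C4–C7, C7a are those of each 2,3-dihydrobenzofuran. The target is (2R,3R) in all three rings, each ring trans.
- The benzylic carbinol of the key-step precursor is syn to the neighbouring aryl-bearing centre, which is what a syn-aldol reaction delivers; an anti-selective allylation would give its epimer. Step 9 erases this configuration, so only the aryl-bearing centre has to be controlled.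
- Step 17 assumes that the sulfide controls the ylide carbon as it does in aldehyde epoxidation. The sulfide enantiomer that furnishes 38 is the one taken.
- Compound 23 is divided between steps 10 and 12.

Step 1
Reactants: 1 2-(3,5-dimethoxyphenyl)acetic acid; 2 (4S)-4-benzyl-1,3-oxazolidin-2-one
Product: 4 (4S)-4-benzyl-3-[2-(3,5-dimethoxyphenyl)acetyl]-1,3-oxazolidin-2-one, via mixed pivalic anhydride 3 (not isolated)
Conditions: t-BuCOCl, Et3N, THF, −20 °C; then 2, LiCl, rt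
Reagents that add atoms: none
Why: N-acylation of the oxazolidinone by the mixed pivalic anhydride formed in situ, with LiCl and Et3N making the carbamate nitrogen nucleophilic enough, is the standard one-pot loading of an Evans auxiliary and creates no stereocentre.

Step 2
Reactants: 4 acyl oxazolidinone; 5 4-(methoxymethoxy)benzaldehyde
Product: 7 (4S)-4-benzyl-3-[(2S,3S)-2-(3,5-dimethoxyphenyl)-3-hydroxy-3-[4-(methoxymethoxy)phenyl]propanoyl]-1,3-oxazolidin-2-one, via dibutylboron enolate 6 (not isolated)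
Conditions: Bu2BOTf, i-Pr2NEt, CH2Cl2, −78 → 0 °C; then 5, −78 → 0 °C; pH 7 buffer, MeOH, H2O2, 0 °C
Reagents that add atoms: none
Why: Evans syn-aldol reaction: the Z boron enolate reacts through a closed chair transition state on the enolate face remote from the benzyl group, which should set the aryl-bearing centre (2S, the future C3 of ring 3) under auxiliary control and the carbinol syn to it.

Step 3
Reactants: 7 syn-aldol adduct
Product: 8 tert-butyldimethylsilyl ether of 7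
Conditions: TBSOTf, 2,6-lutidine, CH2Cl2, −78 → 0 °C
Reagents that add atoms: tert-butyldimethylsilyl trifluoromethanesulfonate, CC(C)(C)[Si](C)(C)OS(=O)(=O)C(F)(F)F
Why: Silylation of the secondary benzylic alcohol with the silyl triflate and a hindered base blocks retro-aldol cleavage and masks the oxygen until ring closure.

Step 4
Reactants: 8 silylated imide
Product: 9 (2R,3S)-3-[(tert-butyldimethylsilyl)oxy]-2-(3,5-dimethoxyphenyl)-3-[4-(methoxymethoxy)phenyl]propan-1-ol
Conditions: LiBH4, MeOH (1 equiv), THF, 0 °C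
Reagents that add atoms: none
Why: Borohydride reduction of the exocyclic imide carbonyl (reductive removal of the Evans auxiliary) gives the primary alcohol without touching the adjacent centre, which is never enolised.

Step 5
Reactants: 10 diethyl (2-oxopropyl)phosphonate
Product: 11 diethyl (1-chloro-2-oxopropyl)phosphonate (racemic)
Conditions: SO2Cl2, CH2Cl2, 0 °C
Reagents that add atoms: sulfuryl chloride, O=S(=O)(Cl)Cl
Why: Electrophilic α-chlorination of the β-ketophosphonate through its enol gives the monochloride; its stereocentre is of no consequence because it becomes an alkene carbon.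

Step 6
Reactants: 9 primary alcohol; 11 chloro ketophosphonate
Product: 13 (3Z,5S,6S)-6-[(tert-butyldimethylsilyl)oxy]-3-chloro-5-(3,5-dimethoxyphenyl)-6-[4-(methoxymethoxy)phenyl]hex-3-en-2-one, via aldehyde 12 (not isolated)
Conditions: Dess–Martin periodinane, NaHCO3, CH2Cl2, 0 °C; then 11, LiCl, i-Pr2NEt, MeCN, 0 °C
Reagents that add atoms: none
Why: Dess–Martin oxidation under buffered conditions is followed directly by Horner–Wadsworth–Emmons olefination under Masamune–Roush conditions, where lithium chelation lets a weak amine deprotonate the acidic chloro ketophosphonate so that the α-aryl aldehyde should not epimerise; the acetyl group is expected trans to the side chain (Z alkene) and any E isomer is removed by chromatography.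

Step 7
Reactants: 13 chloro enone
Product: 15 (3Z,5S,6S)-6-[(tert-butyldimethylsilyl)oxy]-3-chloro-1-diazo-5-(3,5-dimethoxyphenyl)-6-[4-(methoxymethoxy)phenyl]hex-3-en-2-one, via trifluoroacetyl diketone 14 (not isolated)
Conditions: LiN(SiMe3)2, THF, −78 °C; CF3CO2CH2CF3; then MsN3, Et3N, H2O, MeCN, rt
Reagents that add atoms: methanesulfonyl azide, CS(=O)(=O)N=[N+]=[N-]
Why: Detrifluoroacetylative diazo transfer: kinetic enolisation at the methyl group and trifluoroacetylation activate the ketone for diazo transfer from the sulfonyl azide with loss of the trifluoroacetyl group, which avoids acylating diazomethane with an enoyl derivative (competing dipolar cycloaddition to the alkene) and leaves the hindered γ centre untouched.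

Step 8
Reactants: 15 α-diazo enone; 16 ethoxyacetylene
Product: 21 3-chloro-5-ethoxy-2-[(1R,2S)-2-[(tert-butyldimethylsilyl)oxy]-1-(3,5-dimethoxyphenyl)-2-[4-(methoxymethoxy)phenyl]ethyl]phenol, via vinylketene 17 (not isolated), via vinylcyclobutenone 18 (not isolated), via dienylketene 19 (not isolated), via cyclohexadienone 20 (not isolated)
Conditions: 16 (5 equiv), ClCH2CH2Cl, hν (medium-pressure Hg lamp, Pyrex filter), rt; then 80 °C
Reagents that add atoms: none
Why: Photolysis expels nitrogen from 15 and Wolff rearrangement (1,2-shift of the chlorovinyl group) gives vinylketene 17; the electron-rich terminal carbon of ethoxyacetylene adds to the ketene carbonyl carbon and (2+2) closure gives 4-vinylcyclobutenone 18, which on warming opens by four-electron conrotatory cleavage to dienylketene 19. Arene G is closed by six-electron disrotatory electrocyclisation of 19 to cyclohexadienone 20, followed by enolisation to phenol 21. This is the Danheiser benzannulation in its photochemical Wolff form with an alkoxyacetylene, a known route to resorcinol monoethers. No new stereocentre remains, since the sp3 ring carbons of 18 and 20 are transient. The step needs only regioselectivity, which follows from the polarity of ketene and ynol ether and from the connectivity of the enone, so that OH, side chain and Cl land on three adjacent carbons with OEt meta to OH; the Z enone keeps the side chain on the outside of the closing triene. The two existing centres are never α to a carbonyl and the medium is neutral, so they should pass through unchanged.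

Step 9
Reactants: 21 benzannulation phenol
Product: 23 4-[(2R,3R)-4-chloro-3-(3,5-dimethoxyphenyl)-6-ethoxy-2,3-dihydro-1-benzofuran-2-yl]phenol, via triol 22 (not isolated)
Conditions: 3 M HCl, MeOH/THF, 45 °C; then TsOH·H2O (cat.), CH2Cl2, rt
Reagents that add atoms: none
Why: Acid removes the silyl and methoxymethyl groups and ionises the 4-hydroxybenzylic position (p-quinone methide or its protonated form), which the arene G phenol captures in a 5-exo cyclisation; C2 is set trans to the aryl group on C3 under thermodynamic control, so the carbinol configuration does not matter.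

Step 10
Reactants: 23 chloro dihydrobenzofuran phenol
Product: 25 (2R,3R)-4-chloro-6-(triisopropylsilyloxy)-3-[3,5-bis(triisopropylsilyloxy)phenyl]-2-[4-(triisopropylsilyloxy)phenyl]-2,3-dihydro-1-benzofuran, via tetraphenol 24 (not isolated)
Conditions: BBr3, CH2Cl2, −78 → 0 °C, then MeOH; TIPSCl, imidazole, DMF, rt
Reagents that add atoms: triisopropylsilyl chloride, CC(C)[Si](Cl)(C(C)C)C(C)C
Why: Boron tribromide cleaves the two methyl ethers and the ethyl ether at a stage where a transient opening of ring 3 can only reclose to the trans ring, and silylation of the crude tetraphenol installs fluoride-labile protection so that no acid is needed once ring 2 exists.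

Step 11
Reactants: 25 silylated aryl chloride
Product: 26 pinacol boronate of 25 (boron in place of Cl at C4 of arene G)
Conditions: B2pin2, Pd2(dba)3, XPhos, KOAc, dioxane, 100 °C
Reagents that add atoms: bis(pinacolato)diboron, CC1(C)OB(OC1(C)C)B1OC(C)(C)C(C)(C)O1
Why: Miyaura borylation: a bulky electron-rich biarylphosphine enables oxidative addition of the hindered aryl chloride and acetate-assisted transmetalation with the diboron reagent turns C4 of arene G into a nucleophile.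

Step 12
Reactants: 23 chloro dihydrobenzofuran phenol
Product: 27 5-[(2R,3R)-4-chloro-3-(3,5-dimethoxyphenyl)-6-ethoxy-2,3-dihydro-1-benzofuran-2-yl]-2-hydroxybenzaldehyde
Conditions: MgCl2, Et3N, (CH2O)n, MeCN, reflux
Reagents that add atoms: paraformaldehyde (formaldehyde), C=O
Why: Magnesium-mediated ortho-formylation (Casnati–Skattebøl): the magnesium phenoxide delivers formaldehyde to the ortho carbon and a second formaldehyde oxidises the benzylic alkoxide, so only the single free phenol of 23, whose para position is blocked, is functionalised.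

Step 13
Reactants: 27 salicylaldehyde
Product: 29 5-[(2R,3R)-4-chloro-6-(triisopropylsilyloxy)-3-[3,5-bis(triisopropylsilyloxy)phenyl]-2,3-dihydro-1-benzofuran-2-yl]-2-hydroxybenzaldehyde, via tetraphenol aldehyde 28 (not isolated)
Conditions: BBr3, CH2Cl2, −78 → 0 °C, then MeOH; TIPSCl (3.3 equiv), imidazole, CH2Cl2/DMF, 0 °C
Reagents that add atoms: triisopropylsilyl chloride, CC(C)[Si](Cl)(C(C)C)C(C)C
Why: Dealkylation as in step 10 (the aldehyde tolerates boron tribromide), then silylation of the three unhindered phenols; the hydroxyl hydrogen-bonded to the ortho formyl group is the least reactive and should stay free, which is the differentiation that ring 2 needs.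

Step 14
Reactants: 26 aryl boronate; 29 silylated salicylaldehyde
Product: 31 sulfone [arene D carbon ortho to its OH bears CH(SO2C6H4CH3-4) bonded to C4 of arene G; epimers at that carbon], via diarylmethanol 30 (not isolated)
Conditions: [Rh(OH)(cod)]2 (5 mol %), dioxane/H2O (10:1), 80 °C; then p-TolSO2H, CH2Cl2, rt
Reagents that add atoms: p-toluenesulfinic acid, Cc1ccc(cc1)S(=O)O
Why: Rhodium-catalysed 1,2-addition of the aryl boronate to the aldehyde (transmetalation to an aryl–rhodium species, insertion of C=O) joins the halves at C4 of arene G, and the doubly benzylic o-hydroxy carbinol then ionises under the mild acidity of the sulfinic acid and is trapped as the sulfone; the new centre is not controlled and need not be, since it becomes planar in step 17.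

Step 15
Reactants: 32 4-[(tert-butyldimethylsilyl)oxy]benzaldehyde
Product: 33 {4-[(tert-butyldimethylsilyl)oxy]phenyl}methanol
Conditions: NaBH4, MeOH, 0 °C
Reagents that add atoms: none
Why: Simple borohydride reduction of the aldehyde to the benzylic alcohol.

Step 16
Reactants: 33 benzylic alcohol; 34 isothiocineole
Product: 36 6-{4-[(tert-butyldimethylsilyl)oxy]benzyl}-4,7,7-trimethyl-6-thiabicyclo[3.2.1]octan-6-ium triflate, via benzyl bromide 35 (not isolated)
Conditions: CBr4, PPh3, CH2Cl2, 0 °C; then 34, LiOTf, CH2Cl2/H2O, rt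
Reagents that add atoms: lithium trifluoromethanesulfonate, [Li+].[O-]S(=O)(=O)C(F)(F)F
Why: Appel bromination, then S-alkylation of the chiral sulfide on its less hindered face and exchange of bromide for the non-nucleophilic triflate, the usual preparation of benzylsulfonium salts.

Step 17
Reactants: 31 sulfone; 36 chiral benzylsulfonium triflate
Product: 38 protected tetramer chloride (rings 1 to 3 closed and all (2R,3R); Cl at C4 of arene A), via quinone methide 37 (not isolated)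
Conditions: 36 (1.5 equiv, the enantiomer that delivers 2R,3R in ring 2), Cs2CO3, CH2Cl2/MeCN, −20 → 0 °C
Reagents that add atoms: none
Why: Proposed new method: Cs2CO3 expels sulfinate from 31 to give o-quinone methide 37 and deprotonates 36 to the benzylide; conjugate addition of the ylide carbon to the methide carbon (future C3 of ring 2) and SN2 displacement of the sulfide by the arene D phenoxide, with inversion, close ring 2 in a formal (4+1) annulation, the anti betaine leading to the trans ring; the closest known reactions are the (4+1) annulation of sulfonium ylides with o-quinone methides to trans-2,3-dihydrobenzofurans and the epoxidation of aldehydes with isothiocineole-derived benzylides, in which the sulfide fixes the ylide conformation and the face that reacts, so C2 should be set by the reagent and C3 by the trans requirement.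

Step 18
Reactants: 38 protected tetramer chloride; 39 4-[(tert-butyldimethylsilyl)oxy]styrene
Product: 40 nonasilylated target (E stilbene at C4 of arene A)
Conditions: Pd2(dba)3, [(t-Bu)3PH]BF4, Cy2NMe, dioxane, 100 °C
Reagents that add atoms: none
Why: Mizoroki–Heck reaction of the aryl chloride with the styrene, made possible by the bulky trialkylphosphine; syn insertion and syn β-hydride elimination give the E stilbene.

Step 19
Reactants: 40 nonasilylated target
Product: 41 CNP0184803.1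
Conditions: TBAF, AcOH, THF, 0 °C → rt
Reagents that add atoms: none
Why: Fluoride cleaves all nine aryl silyl ethers under acetic-acid-buffered, near-neutral conditions, so that neither the dihydrofuran rings nor the stilbene are exposed to acid or strong base.

Compound list

In the names of 30, 31, 37 and the F compounds, "unit X" is (2R,3R)-6-(triisopropylsilyloxy)-3-[3,5-bis(triisopropylsilyloxy)phenyl]-2-[4-(triisopropylsilyloxy)phenyl]-2,3-dihydro-1-benzofuran-4-yl and "unit Y" is (2R,3R)-4-chloro-6-(triisopropylsilyloxy)-3-[3,5-bis(triisopropylsilyloxy)phenyl]-2,3-dihydro-1-benzofuran-2-yl.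

1 | 2-(3,5-dimethoxyphenyl)acetic acid | COc1cc(CC(=O)O)cc(OC)c1 | starting material
2 | (4S)-4-benzyl-1,3-oxazolidin-2-one | O=C1N[C@@H](Cc2ccccc2)CO1 | starting material
3 | 2-(3,5-dimethoxyphenyl)acetic pivalic anhydride | COc1cc(CC(=O)OC(=O)C(C)(C)C)cc(OC)c1 | intermediate
4 | (4S)-4-benzyl-3-[2-(3,5-dimethoxyphenyl)acetyl]-1,3-oxazolidin-2-one | COc1cc(CC(=O)N2[C@@H](Cc3ccccc3)COC2=O)cc(OC)c1 | intermediate
5 | 4-(methoxymethoxy)benzaldehyde | COCOc1ccc(C=O)cc1 | starting material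
6 | (Z)-dibutylboron enolate of 4 | CCCCB(CCCC)O/C(=C\c1cc(OC)cc(OC)c1)N1[C@@H](Cc2ccccc2)COC1=O | intermediate
7 | (4S)-4-benzyl-3-[(2S,3S)-2-(3,5-dimethoxyphenyl)-3-hydroxy-3-[4-(methoxymethoxy)phenyl]propanoyl]-1,3-oxazolidin-2-one | O=C1OC[C@H](Cc2ccccc2)N1C(=O)[C@@H](c1cc(OC)cc(OC)c1)[C@H](O)c1ccc(OCOC)cc1 | intermediate
8 | (4S)-4-benzyl-3-[(2S,3S)-3-[(tert-butyldimethylsilyl)oxy]-2-(3,5-dimethoxyphenyl)-3-[4-(methoxymethoxy)phenyl]propanoyl]-1,3-oxazolidin-2-one | O=C1OC[C@H](Cc2ccccc2)N1C(=O)[C@@H](c1cc(OC)cc(OC)c1)[C@H](O[Si](C)(C)C(C)(C)C)c1ccc(OCOC)cc1 | intermediate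
9 | (2R,3S)-3-[(tert-butyldimethylsilyl)oxy]-2-(3,5-dimethoxyphenyl)-3-[4-(methoxymethoxy)phenyl]propan-1-ol | OC[C@@H](c1cc(OC)cc(OC)c1)[C@H](O[Si](C)(C)C(C)(C)C)c1ccc(OCOC)cc1 | intermediate
10 | diethyl (2-oxopropyl)phosphonate | CCOP(=O)(CC(C)=O)OCC | starting material
11 | diethyl (1-chloro-2-oxopropyl)phosphonate (racemic) | CCOP(=O)(OCC)C(Cl)C(C)=O | intermediate
12 | (2S,3S)-3-[(tert-butyldimethylsilyl)oxy]-2-(3,5-dimethoxyphenyl)-3-[4-(methoxymethoxy)phenyl]propanal | O=C[C@@H](c1cc(OC)cc(OC)c1)[C@H](O[Si](C)(C)C(C)(C)C)c1ccc(OCOC)cc1 | intermediate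
13 | (3Z,5S,6S)-6-[(tert-butyldimethylsilyl)oxy]-3-chloro-5-(3,5-dimethoxyphenyl)-6-[4-(methoxymethoxy)phenyl]hex-3-en-2-one | CC(=O)/C(Cl)=C/[C@@H](c1cc(OC)cc(OC)c1)[C@H](O[Si](C)(C)C(C)(C)C)c1ccc(OCOC)cc1 | intermediate
14 | (5Z,7S,8S)-8-[(tert-butyldimethylsilyl)oxy]-5-chloro-7-(3,5-dimethoxyphenyl)-1,1,1-trifluoro-8-[4-(methoxymethoxy)phenyl]oct-5-ene-2,4-dione | FC(F)(F)C(=O)CC(=O)/C(Cl)=C/[C@@H](c1cc(OC)cc(OC)c1)[C@H](O[Si](C)(C)C(C)(C)C)c1ccc(OCOC)cc1 | intermediate
15 | (3Z,5S,6S)-6-[(tert-butyldimethylsilyl)oxy]-3-chloro-1-diazo-5-(3,5-dimethoxyphenyl)-6-[4-(methoxymethoxy)phenyl]hex-3-en-2-one | [N-]=[N+]=CC(=O)/C(Cl)=C/[C@@H](c1cc(OC)cc(OC)c1)[C@H](O[Si](C)(C)C(C)(C)C)c1ccc(OCOC)cc1 | intermediate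
16 | ethoxyacetylene | CCOC#C | starting material
17 | (3Z,5S,6S)-6-[(tert-butyldimethylsilyl)oxy]-3-chloro-5-(3,5-dimethoxyphenyl)-6-[4-(methoxymethoxy)phenyl]hexa-1,3-dien-1-one (vinylketene) | O=C=C/C(Cl)=C/[C@@H](c1cc(OC)cc(OC)c1)[C@H](O[Si](C)(C)C(C)(C)C)c1ccc(OCOC)cc1 | intermediate
18 | 3-ethoxy-4-[(1Z,3S,4S)-4-[(tert-butyldimethylsilyl)oxy]-1-chloro-3-(3,5-dimethoxyphenyl)-4-[4-(methoxymethoxy)phenyl]but-1-en-1-yl]cyclobut-2-en-1-one (epimers at the ring carbon) | CCOC1=CC(=O)C1/C(Cl)=C/[C@@H](c1cc(OC)cc(OC)c1)[C@H](O[Si](C)(C)C(C)(C)C)c1ccc(OCOC)cc1 | intermediate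
19 | (3E,5Z,7S,8S)-8-[(tert-butyldimethylsilyl)oxy]-5-chloro-7-(3,5-dimethoxyphenyl)-3-ethoxy-8-[4-(methoxymethoxy)phenyl]octa-1,3,5-trien-1-one (dienylketene) | O=C=C/C(OCC)=C\C(Cl)=C\[C@@H](c1cc(OC)cc(OC)c1)[C@H](O[Si](C)(C)C(C)(C)C)c1ccc(OCOC)cc1 | intermediate
20 | 5-chloro-3-ethoxy-6-[(1S,2S)-2-[(tert-butyldimethylsilyl)oxy]-1-(3,5-dimethoxyphenyl)-2-[4-(methoxymethoxy)phenyl]ethyl]cyclohexa-2,4-dien-1-one (epimers at C6) | CCOC1=CC(=O)C([C@@H](c2cc(OC)cc(OC)c2)[C@H](O[Si](C)(C)C(C)(C)C)c2ccc(OCOC)cc2)C(Cl)=C1 | intermediate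
21 | 3-chloro-5-ethoxy-2-[(1R,2S)-2-[(tert-butyldimethylsilyl)oxy]-1-(3,5-dimethoxyphenyl)-2-[4-(methoxymethoxy)phenyl]ethyl]phenol | Oc1cc(OCC)cc(Cl)c1[C@@H](c1cc(OC)cc(OC)c1)[C@H](O[Si](C)(C)C(C)(C)C)c1ccc(OCOC)cc1 | intermediate
22 | 3-chloro-2-[(1R,2S)-1-(3,5-dimethoxyphenyl)-2-hydroxy-2-(4-hydroxyphenyl)ethyl]-5-ethoxyphenol | Oc1cc(OCC)cc(Cl)c1[C@@H](c1cc(OC)cc(OC)c1)[C@H](O)c1ccc(O)cc1 | intermediate
23 | 4-[(2R,3R)-4-chloro-3-(3,5-dimethoxyphenyl)-6-ethoxy-2,3-dihydro-1-benzofuran-2-yl]phenol | Clc1cc(OCC)cc2c1[C@@H](c1cc(OC)cc(OC)c1)[C@H](c1ccc(O)cc1)O2 | intermediate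
24 | 5-[(2R,3R)-4-chloro-6-hydroxy-2-(4-hydroxyphenyl)-2,3-dihydro-1-benzofuran-3-yl]benzene-1,3-diol | Clc1cc(O)cc2c1[C@@H](c1cc(O)cc(O)c1)[C@H](c1ccc(O)cc1)O2 | intermediate
25 | (2R,3R)-4-chloro-6-(triisopropylsilyloxy)-3-[3,5-bis(triisopropylsilyloxy)phenyl]-2-[4-(triisopropylsilyloxy)phenyl]-2,3-dihydro-1-benzofuran | Clc1cc(O[Si](C(C)C)(C(C)C)C(C)C)cc2c1[C@@H](c1cc(O[Si](C(C)C)(C(C)C)C(C)C)cc(O[Si](C(C)C)(C(C)C)C(C)C)c1)[C@H](c1ccc(O[Si](C(C)C)(C(C)C)C(C)C)cc1)O2 | intermediate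
26 | 2-(unit X)-4,4,5,5-tetramethyl-1,3,2-dioxaborolane | CC1(C)OB(OC1(C)C)c1cc(O[Si](C(C)C)(C(C)C)C(C)C)cc2c1[C@@H](c1cc(O[Si](C(C)C)(C(C)C)C(C)C)cc(O[Si](C(C)C)(C(C)C)C(C)C)c1)[C@H](c1ccc(O[Si](C(C)C)(C(C)C)C(C)C)cc1)O2 | intermediate
27 | 5-[(2R,3R)-4-chloro-3-(3,5-dimethoxyphenyl)-6-ethoxy-2,3-dihydro-1-benzofuran-2-yl]-2-hydroxybenzaldehyde | Clc1cc(OCC)cc2c1[C@@H](c1cc(OC)cc(OC)c1)[C@H](c1ccc(O)c(C=O)c1)O2 | intermediate
28 | 5-[(2R,3R)-4-chloro-3-(3,5-dihydroxyphenyl)-6-hydroxy-2,3-dihydro-1-benzofuran-2-yl]-2-hydroxybenzaldehyde | Clc1cc(O)cc2c1[C@@H](c1cc(O)cc(O)c1)[C@H](c1ccc(O)c(C=O)c1)O2 | intermediate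
29 | 2-hydroxy-5-(unit Y)benzaldehyde | Clc1cc(O[Si](C(C)C)(C(C)C)C(C)C)cc2c1[C@@H](c1cc(O[Si](C(C)C)(C(C)C)C(C)C)cc(O[Si](C(C)C)(C(C)C)C(C)C)c1)[C@H](c1ccc(O)c(C=O)c1)O2 | intermediate
30 | [2-hydroxy-5-(unit Y)phenyl](unit X)methanol (epimers at the carbinol) | Clc1cc(O[Si](C(C)C)(C(C)C)C(C)C)cc2c1[C@@H](c1cc(O[Si](C(C)C)(C(C)C)C(C)C)cc(O[Si](C(C)C)(C(C)C)C(C)C)c1)[C@H](c1ccc(O)c(c1)C(O)c1cc(O[Si](C(C)C)(C(C)C)C(C)C)cc3c1[C@@H](c1cc(O[Si](C(C)C)(C(C)C)C(C)C)cc(O[Si](C(C)C)(C(C)C)C(C)C)c1)[C@H](c1ccc(O[Si](C(C)C)(C(C)C)C(C)C)cc1)O3)O2 | intermediate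
31 | 2-[(unit X)(4-methylbenzenesulfonyl)methyl]-4-(unit Y)phenol (epimers at the sulfonyl-bearing carbon) | Clc1cc(O[Si](C(C)C)(C(C)C)C(C)C)cc2c1[C@@H](c1cc(O[Si](C(C)C)(C(C)C)C(C)C)cc(O[Si](C(C)C)(C(C)C)C(C)C)c1)[C@H](c1ccc(O)c(c1)C(S(=O)(=O)c1ccc(C)cc1)c1cc(O[Si](C(C)C)(C(C)C)C(C)C)cc3c1[C@@H](c1cc(O[Si](C(C)C)(C(C)C)C(C)C)cc(O[Si](C(C)C)(C(C)C)C(C)C)c1)[C@H](c1ccc(O[Si](C(C)C)(C(C)C)C(C)C)cc1)O3)O2 | intermediate
32 | 4-[(tert-butyldimethylsilyl)oxy]benzaldehyde | CC(C)(C)[Si](C)(C)Oc1ccc(C=O)cc1 | starting material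
33 | {4-[(tert-butyldimethylsilyl)oxy]phenyl}methanol | CC(C)(C)[Si](C)(C)Oc1ccc(CO)cc1 | intermediate
34 | 4,7,7-trimethyl-6-thiabicyclo[3.2.1]octane (isothiocineole, one enantiomer; the SMILES of 34 and 36 omit its configuration) | CC1CCC2CC1SC2(C)C | starting material
35 | 1-(bromomethyl)-4-[(tert-butyldimethylsilyl)oxy]benzene | CC(C)(C)[Si](C)(C)Oc1ccc(CBr)cc1 | intermediate
36 | 6-{4-[(tert-butyldimethylsilyl)oxy]benzyl}-4,7,7-trimethyl-6-thiabicyclo[3.2.1]octan-6-ium trifluoromethanesulfonate (one diastereomer at sulfur, benzyl on the less hindered face) | CC1CCC2CC1[S+](Cc1ccc(O[Si](C)(C)C(C)(C)C)cc1)C2(C)C.[O-]S(=O)(=O)C(F)(F)F | intermediate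
37 | 6-[(unit X)methylidene]-4-(unit Y)cyclohexa-2,4-dien-1-one (o-quinone methide of arene D) | Clc1cc(O[Si](C(C)C)(C(C)C)C(C)C)cc2c1[C@@H](c1cc(O[Si](C(C)C)(C(C)C)C(C)C)cc(O[Si](C(C)C)(C(C)C)C(C)C)c1)[C@H](C1=CC(=Cc3cc(O[Si](C(C)C)(C(C)C)C(C)C)cc4c3[C@@H](c3cc(O[Si](C(C)C)(C(C)C)C(C)C)cc(O[Si](C(C)C)(C(C)C)C(C)C)c3)[C@H](c3ccc(O[Si](C(C)C)(C(C)C)C(C)C)cc3)O4)C(=O)C=C1)O2 | intermediate
38 | protected tetramer chloride: the target skeleton with all three rings (2R,3R), Cl at C4 of arene A in place of the styryl group, triisopropylsilyl ethers on the seven oxygens of the ring 1 and ring 3 units and a tert-butyldimethylsilyl ether on the 4-oxyphenyl group at C2 of ring 2 | Clc1cc(O[Si](C(C)C)(C(C)C)C(C)C)cc2c1[C@@H](c1cc(O[Si](C(C)C)(C(C)C)C(C)C)cc(O[Si](C(C)C)(C(C)C)C(C)C)c1)[C@H](c1ccc3c(c1)[C@@H](c1cc(O[Si](C(C)C)(C(C)C)C(C)C)cc4c1[C@@H](c1cc(O[Si](C(C)C)(C(C)C)C(C)C)cc(O[Si](C(C)C)(C(C)C)C(C)C)c1)[C@H](c1ccc(O[Si](C(C)C)(C(C)C)C(C)C)cc1)O4)[C@H](c1ccc(O[Si](C)(C)C(C)(C)C)cc1)O3)O2 | intermediate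
39 | 4-[(tert-butyldimethylsilyl)oxy]styrene | CC(C)(C)[Si](C)(C)Oc1ccc(C=C)cc1 | starting material
40 | nonasilylated target: 38 with (E)-2-{4-[(tert-butyldimethylsilyl)oxy]phenyl}ethenyl in place of Cl | CC(C)(C)[Si](C)(C)Oc1ccc(/C=C/c2cc(O[Si](C(C)C)(C(C)C)C(C)C)cc3c2[C@@H](c2cc(O[Si](C(C)C)(C(C)C)C(C)C)cc(O[Si](C(C)C)(C(C)C)C(C)C)c2)[C@H](c2ccc4c(c2)[C@@H](c2cc(O[Si](C(C)C)(C(C)C)C(C)C)cc5c2[C@@H](c2cc(O[Si](C(C)C)(C(C)C)C(C)C)cc(O[Si](C(C)C)(C(C)C)C(C)C)c2)[C@H](c2ccc(O[Si](C(C)C)(C(C)C)C(C)C)cc2)O5)[C@H](c2ccc(O[Si](C)(C)C(C)(C)C)cc2)O4)O3)cc1 | intermediate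
41 | CNP0184803.1 (all three dihydrofuran rings (2R,3R), E stilbene) | Oc1ccc(/C=C/c2cc(O)cc3c2[C@@H](c2cc(O)cc(O)c2)[C@H](c2ccc4c(c2)[C@@H](c2cc(O)cc5c2[C@@H](c2cc(O)cc(O)c2)[C@H](c2ccc(O)cc2)O5)[C@H](c2ccc(O)cc2)O4)O3)cc1 | target

Total step count: 19.
Longest linear sequence: 14 steps (1–4, 6–9, 12–14, 17–19; the branch through steps 10 and 11 is equally long).

Steps most likely to fail

1. Step 17 (proposed new method). The transfer of chirality from the sulfonium ylide to the quinone methide may be incomplete, so that both faces of the methide carbon are attacked, or the benzylide may be protonated or rearrange faster than it adds. The fallback is a rhodium-carbene C–H insertion, a known way to 2,3-diaryl-2,3-dihydrobenzofurans. It sets out from diarylmethanol 30 (isolated after the addition of step 14) and bromide 35. O-Alkylation of the arene D phenol (K2CO3, acetone) gives the 4-silyloxybenzyl ether F1, and oxidation with MnO2 gives the diaryl ketone F2. Hydrazine hydrate (AcOH cat., EtOH, 80 °C) gives the hydrazone F3, and MnO2 (CH2Cl2, 0 °C) gives the diaryldiazomethane F4. Rh2(R-PTAD)4 (dirhodium tetrakis[(R)-N-phthaloyl-1-adamantylglycinate], or its mirror image, whichever delivers 3R) then inserts the carbene into the benzylic ether C–H bond. In this reaction class the cis ring is expected first, here F5 with ring 2 (2S,3R). A short treatment with CF3CO2H (cat., CH2Cl2, −20 °C) equilibrates C2 through the 4-silyloxybenzylic cation to the trans ring, and the route is rejoined at 38.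

2. Step 8 (key step). Capture of the vinylketene by the phenol already formed, ketene dimerisation or competing photochemistry of the chloro enone could divert the cascade before the six-electron closure. The fallback buys arene G instead of building it. 5-Chlororesorcinol F6 is acylated with 3,5-dimethoxybenzoyl chloride F7 (AlCl3, Friedel–Crafts, at the position ortho to one hydroxyl, para to the other and next to Cl) to give benzophenone F8. The non-chelated hydroxyl is ethylated (EtI, K2CO3, acetone) to F9 and the chelated one is benzylated with 35 (K2CO3, DMF) to F10. Hydrazine hydrate gives hydrazone F11, MnO2 gives the diazo compound F12, and Rh2(R-PTAD)4 (or its mirror image) closes ring 3 by C–H insertion to the cis-dihydrobenzofuran F13, the catalyst setting C3. TBAF frees the cis phenol F14, and TsOH (cat., CH2Cl2) equilibrates C2 to trans through the quinone methide. The route is rejoined at 23.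

3. Step 14. Transmetalation and carbonyl insertion may be slow for the ortho-substituted boronate, so that protodeboronation outruns the addition. The fallback uses a stoichiometric arylzinc reagent and sets out from 26. NaIO4 and NH4OAc (acetone/H2O) free the boronic acid F15, and boron–zinc exchange with Et2Zn (toluene, 60 °C) gives the aryl(ethyl)zinc F16. This adds at 0 °C to the zinc phenoxide of aldehyde 29, whose chelated carbonyl is activated. The product is diarylmethanol 30, where the route is rejoined.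

Further compounds
F1 | step 17 | {2-({4-[(tert-butyldimethylsilyl)oxy]phenyl}methoxy)-5-(unit Y)phenyl}(unit X)methanol | Clc1cc(O[Si](C(C)C)(C(C)C)C(C)C)cc2c1[C@@H](c1cc(O[Si](C(C)C)(C(C)C)C(C)C)cc(O[Si](C(C)C)(C(C)C)C(C)C)c1)[C@H](c1ccc(OCc5ccc(O[Si](C)(C)C(C)(C)C)cc5)c(c1)C(O)c1cc(O[Si](C(C)C)(C(C)C)C(C)C)cc3c1[C@@H](c1cc(O[Si](C(C)C)(C(C)C)C(C)C)cc(O[Si](C(C)C)(C(C)C)C(C)C)c1)[C@H](c1ccc(O[Si](C(C)C)(C(C)C)C(C)C)cc1)O3)O2
F2 | step 17 | diaryl ketone from F1 (C=O in place of CHOH) | Clc1cc(O[Si](C(C)C)(C(C)C)C(C)C)cc2c1[C@@H](c1cc(O[Si](C(C)C)(C(C)C)C(C)C)cc(O[Si](C(C)C)(C(C)C)C(C)C)c1)[C@H](c1ccc(OCc5ccc(O[Si](C)(C)C(C)(C)C)cc5)c(c1)C(=O)c1cc(O[Si](C(C)C)(C(C)C)C(C)C)cc3c1[C@@H](c1cc(O[Si](C(C)C)(C(C)C)C(C)C)cc(O[Si](C(C)C)(C(C)C)C(C)C)c1)[C@H](c1ccc(O[Si](C(C)C)(C(C)C)C(C)C)cc1)O3)O2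
F3 | step 17 | hydrazone of F2 | Clc1cc(O[Si](C(C)C)(C(C)C)C(C)C)cc2c1[C@@H](c1cc(O[Si](C(C)C)(C(C)C)C(C)C)cc(O[Si](C(C)C)(C(C)C)C(C)C)c1)[C@H](c1ccc(OCc5ccc(O[Si](C)(C)C(C)(C)C)cc5)c(c1)C(=NN)c1cc(O[Si](C(C)C)(C(C)C)C(C)C)cc3c1[C@@H](c1cc(O[Si](C(C)C)(C(C)C)C(C)C)cc(O[Si](C(C)C)(C(C)C)C(C)C)c1)[C@H](c1ccc(O[Si](C(C)C)(C(C)C)C(C)C)cc1)O3)O2
F4 | step 17 | diaryldiazomethane from F3 | Clc1cc(O[Si](C(C)C)(C(C)C)C(C)C)cc2c1[C@@H](c1cc(O[Si](C(C)C)(C(C)C)C(C)C)cc(O[Si](C(C)C)(C(C)C)C(C)C)c1)[C@H](c1ccc(OCc5ccc(O[Si](C)(C)C(C)(C)C)cc5)c(c1)C(=[N+]=[N-])c1cc(O[Si](C(C)C)(C(C)C)C(C)C)cc3c1[C@@H](c1cc(O[Si](C(C)C)(C(C)C)C(C)C)cc(O[Si](C(C)C)(C(C)C)C(C)C)c1)[C@H](c1ccc(O[Si](C(C)C)(C(C)C)C(C)C)cc1)O3)O2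
F5 | step 17 | C2 epimer of 38 in ring 2 (ring 2 cis, (2S,3R); rings 1 and 3 (2R,3R)) | Clc1cc(O[Si](C(C)C)(C(C)C)C(C)C)cc2c1[C@@H](c1cc(O[Si](C(C)C)(C(C)C)C(C)C)cc(O[Si](C(C)C)(C(C)C)C(C)C)c1)[C@H](c1ccc3c(c1)[C@@H](c1cc(O[Si](C(C)C)(C(C)C)C(C)C)cc4c1[C@@H](c1cc(O[Si](C(C)C)(C(C)C)C(C)C)cc(O[Si](C(C)C)(C(C)C)C(C)C)c1)[C@H](c1ccc(O[Si](C(C)C)(C(C)C)C(C)C)cc1)O4)[C@@H](c1ccc(O[Si](C)(C)C(C)(C)C)cc1)O3)O2
F6 | step 8 | 5-chlorobenzene-1,3-diol (commercial) | Oc1cc(O)cc(Cl)c1
F7 | step 8 | 3,5-dimethoxybenzoyl chloride (commercial) | COc1cc(cc(OC)c1)C(Cl)=O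
F8 | step 8 | (2-chloro-4,6-dihydroxyphenyl)(3,5-dimethoxyphenyl)methanone | COc1cc(cc(OC)c1)C(=O)c1c(O)cc(O)cc1Cl
F9 | step 8 | (2-chloro-4-ethoxy-6-hydroxyphenyl)(3,5-dimethoxyphenyl)methanone | CCOc1cc(O)c(c(Cl)c1)C(=O)c1cc(OC)cc(OC)c1
F10 | step 8 | [2-({4-[(tert-butyldimethylsilyl)oxy]phenyl}methoxy)-6-chloro-4-ethoxyphenyl](3,5-dimethoxyphenyl)methanone | CCOc1cc(OCc2ccc(O[Si](C)(C)C(C)(C)C)cc2)c(c(Cl)c1)C(=O)c1cc(OC)cc(OC)c1
F11 | step 8 | hydrazone of F10 | CCOc1cc(OCc2ccc(O[Si](C)(C)C(C)(C)C)cc2)c(c(Cl)c1)C(=NN)c1cc(OC)cc(OC)c1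
F12 | step 8 | diaryldiazomethane from F11 | CCOc1cc(OCc2ccc(O[Si](C)(C)C(C)(C)C)cc2)c(c(Cl)c1)C(=[N+]=[N-])c1cc(OC)cc(OC)c1
F13 | step 8 | (2S,3R)-2-{4-[(tert-butyldimethylsilyl)oxy]phenyl}-4-chloro-3-(3,5-dimethoxyphenyl)-6-ethoxy-2,3-dihydro-1-benzofuran (cis) | Clc1cc(OCC)cc2c1[C@@H](c1cc(OC)cc(OC)c1)[C@@H](c1ccc(O[Si](C)(C)C(C)(C)C)cc1)O2
F14 | step 8 | 4-[(2S,3R)-4-chloro-3-(3,5-dimethoxyphenyl)-6-ethoxy-2,3-dihydro-1-benzofuran-2-yl]phenol (cis) | Clc1cc(OCC)cc2c1[C@@H](c1cc(OC)cc(OC)c1)[C@@H](c1ccc(O)cc1)O2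
F15 | step 14 | (unit X)boronic acid | OB(O)c1cc(O[Si](C(C)C)(C(C)C)C(C)C)cc2c1[C@@H](c1cc(O[Si](C(C)C)(C(C)C)C(C)C)cc(O[Si](C(C)C)(C(C)C)C(C)C)c1)[C@H](c1ccc(O[Si](C(C)C)(C(C)C)C(C)C)cc1)O2
F16 | step 14 | ethyl(unit X)zinc | CC[Zn]c1cc(O[Si](C(C)C)(C(C)C)C(C)C)cc2c1[C@@H](c1cc(O[Si](C(C)C)(C(C)C)C(C)C)cc(O[Si](C(C)C)(C(C)C)C(C)C)c1)[C@H](c1ccc(O[Si](C(C)C)(C(C)C)C(C)C)cc1)O2
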